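I take the starting material, target and isomer of the product in this closed flask to add up to the charge, so the ratio of target to isomer of the product, R, tells how the converted part of one fixed stock is split at a given time.

in all of them: starting material 0.17 M; added ligand 0.39 mM
- violet: catalyst 0.1 mol%; run made earlier
- ochre: catalyst 0.15 mol%; run made earlier
- flask: catalyst 0.2 mol%; time 2.0 min

- violet (time / s: target / %, isomer of the product / %): 10.0: 5.3, 1.7; 15.0: 3.6, 2.3; 25.0: 10.2, 2.3; 40.0: 11.0, 2.9; 80.0: 18.6, 8.7; 120: 21.6, 17.3
- ochre (time / s: target / %, isomer of the product / %): 10.0: 5.0, 3.8; 25.0: 9.3, 2.2; 40.0: 13.0, 5.3; 60.0: 16.7, 9.5; 90.0: 19.7, 13.6; 120: 20.5, 19.0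

(scatter of a reading: 1 percentage point)



- ratio of target to isomer of the product at 2.5 s
- ratio of target to isomer of the product at 2.0 min

The violet run, the ochre run and the flask share 0.17 M of starting material and 0.39 mM of added ligand, so their catalyst loading changes ρ, the added ligand charged per catalyst charged: 2.29 in violet, 1.53 in ochre and 1.15 in the flask. At 120 s the readings give R = 1.25 in violet, higher than the 1.08 in ochre, and both ratios carry the scatter of 1 percentage point on each reading. I draw a straight line through these two points, and its slope is 0.222. This s, the gain in R per unit of ρ at fixed starting material and time, takes me from ochre down to the ρ of the flask, where my reckoning gives R = 0.994 at 2.0 min. The earliest readings come later than 2.5 s, so I reckon no early ratio of my own.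

The forecast gives 1 at 2.5 s and 1.05 at 2.0 min, which is above my line; it notes the flask has “ligand only slightly in excess”.

The flask gives 0.873 at 2.5 s and 1.03 at 2.0 min, so both forecast values hold within their margins, and my line's 0.994 stands 0.0360 below the flask's ratio at 2.0 min.

    starting material ⇌ target (K = 1.90, k = 0.00407 s⁻¹)
    target ⇌ isomer of the product (K = 2.70, k = 0.00909 s⁻¹)
    isomer of the product + catalyst ⇌ starting material + catalyst, rate k3*[catalyst]*[isomer of the product] forward; the back reaction follows from the equilibrium constant (k = 3.16 M⁻¹ s⁻¹)
    catalyst + added ligand ⇌ idle complex (K = 63000 M⁻¹, k = 429 M⁻¹ s⁻¹)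

A neighbouring flask, like this one but with 9.8 × 10⁻⁴ M of added ligand, has ρ = 2.88, and s, read with the added ligand held and the catalyst changed, carried on from violet gives R = 1.38; that neighbour gives 1.43 at 2.0 min. At that time its target is 22.0 % against 21.8 % in the flask, while its isomer of the product is lower, 15.4 % against 21.3 %. In that neighbour at 2.0 min, 97.6 % of the catalyst stands as idle complex and 2.39 % stands free.

(The readings were generated by integration with constants of no real substance; noise was put on by code.)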